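**Retrosynthetic overview**

1. Prostanoid numbering is used (C1 ester carbon, ring C8–C12, octenyl chain C13–C20). The strategy rests on C10, the only ring carbon that bears chlorine, lying between the C9 carbonyl and C11: taking it out of the five-membered ring leaves a four-membered ring C8–C9–C11–C12 in which C12 carries two identical CH2 arms and is not yet stereogenic.
2. Late disconnections: O12–Si; then C6–C7 (Suzuki coupling of a 7Z enol triflate with the 5E alkenylboronate from methyl hex-5-ynoate); then C7–C8 (formylation of C8).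
3. Key disconnection: C9–C10 and C10–C11. Dichlorocarbene from chloroform adds across the C9=C11 enol ether bond of an (S)-siloxycyclobutene and the adduct opens to the 2-chlorocyclopent-2-enone.
4. The cyclobutene comes from the achiral 3-siloxy-3-octenylcyclobutanone by enolisation of one enantiotopic CH2 with a chiral lithium amide (this sets C12). The cyclobutanone comes from dichloroketene [2+2] on the 2-siloxy-1-alkene made by methylenation of the TBS ester of (Z)-non-3-enoic acid, then dechlorination.
5. Ring order: the four-membered ring first (step 4), enlarged in step 7 to the five-membered ring, the only ring of the target.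

Key step: step 7

Assumption: of the two equally available enantiomers of the chiral amide, whichever delivers the (S) enol ether from this cyclobutanone is taken.

**Route**

Step 1
Reactants: 1 (Z)-non-3-en-1-ol
Product: 2 (Z)-non-3-enoic acid
Conditions: CrO3, H2SO4, H2O, acetone, 0 °C
Reagents that add atoms: water, O
Why: Jones oxidation takes the primary alcohol through the aldehyde hydrate to the acid; at 0 °C and short contact the β,γ-(Z)-alkene should be neither conjugated nor isomerised, as is usual for (Z)-alk-3-enoic acids.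

Step 2
Reactants: 2 (Z)-non-3-enoic acid; 3 tert-butyldimethylsilyl chloride
Product: 4 tert-butyldimethylsilyl (Z)-non-3-enoate
Conditions: TBSCl, imidazole, CH2Cl2, 0 °C → rt; non-aqueous work-up
Reagents that add atoms: tert-butyldimethylsilyl chloride 3, CC(C)(C)[Si](C)(C)Cl
Why: Silylation of the carboxylic acid with the silyl chloride and imidazole gives the silyl ester, whose silicon later becomes the protecting group on the C12 oxygen.

Step 3
Reactants: 4 tert-butyldimethylsilyl (Z)-non-3-enoate; 5 dimethyltitanocene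
Product: 7 tert-butyl{[(4Z)-deca-1,4-dien-2-yl]oxy}dimethylsilane, via titanocene methylidene 6 (not isolated)
Conditions: Cp2TiMe2, toluene, 70 °C, dark
Reagents that add atoms: dimethyltitanocene 5, C[Ti](C)(C1C=CC=C1)C1C=CC=C1
Why: Petasis methylenation: on heating the reagent gives titanocene methylidene, which turns the ester C=O into C=CH2 through an oxatitanacyclobutane and so gives the regiodefined 2-siloxy-1-alkene; the reagent is not basic, so the β,γ-alkene should not move into conjugation.

Step 4
Reactants: 7 tert-butyl{[(4Z)-deca-1,4-dien-2-yl]oxy}dimethylsilane; 8 trichloroacetyl chloride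
Product: 10 racemic 3-(tert-butyldimethylsilyloxy)-2,2-dichloro-3-[(Z)-oct-2-enyl]cyclobutan-1-one, via dichloroketene 9 (not isolated)
Conditions: Cl3CCOCl (slow addition), Zn–Cu, DME, Et2O, rt
Reagents that add atoms: trichloroacetyl chloride 8, ClC(Cl)(Cl)C(Cl)=O
Why: Ketene–alkene [2+2] cycloaddition with dichloroketene made in situ by zinc dechlorination: the electron-rich silyl enol ether should react far faster than the isolated C14=C15 alkene, its CH2 terminus bonding to the ketene carbonyl carbon so that CCl2 ends next to C12; the C12 centre formed here as a racemate loses its stereogenicity in step 5.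

Step 5
Reactants: 10 racemic 3-(tert-butyldimethylsilyloxy)-2,2-dichloro-3-[(Z)-oct-2-enyl]cyclobutan-1-one
Product: 11 3-(tert-butyldimethylsilyloxy)-3-[(Z)-oct-2-enyl]cyclobutan-1-one
Conditions: Zn, AcOH, rt
Reagents that add atoms: none
Why: Zinc reduction of the α,α-dichloro ketone (zinc enolate protonated by acetic acid) removes both chlorines and leaves the achiral cyclobutanone whose two CH2 groups, the future C8 and C11, are enantiotopic; the tertiary silyl ether and the alkene are inert.

Step 6
Reactants: 11 3-(tert-butyldimethylsilyloxy)-3-[(Z)-oct-2-enyl]cyclobutan-1-one; 12 chlorotrimethylsilane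
Product: 14 (S)-3-(tert-butyldimethylsilyloxy)-3-[(Z)-oct-2-enyl]-1-(trimethylsilyloxy)cyclobut-1-ene, via lithium cyclobutenolate 13 (not isolated)
Conditions: C2-symmetric bis(1-phenylethyl)amine (the enantiomer that gives 14), n-BuLi, LiCl, TMSCl (present from the start), THF, −100 °C; pentane, filtration through Et3N-deactivated silica; kept at or below 0 °C and used at once
Reagents that add atoms: chlorotrimethylsilane 12, C[Si](C)(C)Cl
Why: Enantioselective deprotonation of a prochiral ketone by a C2-symmetric chiral lithium amide with in situ silyl trapping, a known desymmetrisation of 3-substituted cyclobutanones: the base takes a hydrogen from one of the two enantiotopic methylenes and so fixes C12 (ring puckering places the octenyl chain pseudo-equatorial and leaves the pseudo-axial hydrogens anti to the siloxy group as the reactive ones), and the chlorosilane traps the enolate before it can lose silanolate or equilibrate.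

Step 7
Reactants: 14 (S)-3-(tert-butyldimethylsilyloxy)-3-[(Z)-oct-2-enyl]-1-(trimethylsilyloxy)cyclobut-1-ene; 15 chloroform
Product: 18 (S)-4-(tert-butyldimethylsilyloxy)-2-chloro-4-[(Z)-oct-2-enyl]cyclopent-2-en-1-one, via dichlorocarbene 16 (not isolated), via 5,5-dichlorobicyclo[2.1.0]pentane adduct 17 (not isolated)
Conditions: CHCl3 (5 equiv), KOt-Bu (solid, in portions), pentane, −30 → 0 °C; pH 7 buffer
Reagents that add atoms: chloroform 15, ClC(Cl)Cl
Why: The electrophilic carbene adds in a [2+1] step to the electron-rich C9=C11 enol ether bond, forming C9–C10 and C10–C11; the 5,5-dichloro-1-siloxybicyclo[2.1.0]pentane is too strained to persist and undergoes two-electron disrotatory cyclopropyl-to-allyl opening in which the fusion bond C9–C11 breaks as the endo chloride leaves, the C9 siloxy group stabilising the cation until chloride removes the trimethylsilyl group. The closest known reaction type is the dihalocarbene ring expansion of cyclic trimethylsilyl enol ethers to 2-halocycloalk-2-enones, applied here to a cyclobutenyl ether, for which the opening should be spontaneous below 0 °C. The five-membered ring C8–C9–C10–C11–C12 is therefore formed by one-carbon enlargement of the four-membered ring (C10 inserted between C9 and C11) and not by a cyclisation. No stereocentre is created: the two transient ring-fusion centres vanish on opening, and C12, which is not touched, keeps the configuration set in step 6. The step needs chemoselectivity for the enol ether over the C14=C15 alkene, secured by the much higher nucleophilicity of the silyl enol ether towards the carbene and by limiting the base, and it needs C10 to end beside C11, secured by the position of the enol double bond. Adding the solid base in portions to substrate and excess chloroform keeps free alkoxide low, which should protect both the enol ether and the base-sensitive product.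

Step 8
Reactants: 18 (S)-4-(tert-butyldimethylsilyloxy)-2-chloro-4-[(Z)-oct-2-enyl]cyclopent-2-en-1-one; 19 2,2,2-trifluoroethyl formate
Product: 21 (4R,5Z)-4-(tert-butyldimethylsilyloxy)-2-chloro-5-(hydroxymethylidene)-4-[(Z)-oct-2-enyl]cyclopent-2-en-1-one, via lithium dienolate 20 (not isolated)
Conditions: LDA, THF, −78 °C; HCO2CH2CF3, −78 °C; cold 1 M HCl
Reagents that add atoms: 2,2,2-trifluoroethyl formate 19, O=COCC(F)(F)F
Why: Kinetic deprotonation at C8, the only enolisable position (C11–H is vinylic, C12 is quaternary), and Claisen-type C-formylation of the lithium enolate by the activated formate should give the β-keto aldehyde as its hydrogen-bonded (Z)-hydroxymethylene tautomer; C12 is untouched, its descriptor changing from S to R only because C8, now sp2, outranks C11.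

Step 9
Reactants: 21 (4R,5Z)-4-(tert-butyldimethylsilyloxy)-2-chloro-5-(hydroxymethylidene)-4-[(Z)-oct-2-enyl]cyclopent-2-en-1-one; 22 trifluoromethanesulfonic anhydride
Product: 24 (Z)-[(2R)-2-(tert-butyldimethylsilyloxy)-4-chloro-2-[(Z)-oct-2-enyl]-5-oxocyclopent-3-en-1-ylidene]methyl trifluoromethanesulfonate, via lithium chelate 23 (not isolated)
Conditions: LiHMDS, Et2O, −78 °C; Tf2O, −78 °C; used without storage
Reagents that add atoms: trifluoromethanesulfonic anhydride 22, O=S(=O)(OS(=O)(=O)C(F)(F)F)C(F)(F)F
Why: O-sulfonylation of a β-dicarbonyl enolate under chelation control: in ether, lithium bridges the C9 carbonyl oxygen and the C7 oxygen and holds the enolate U-shaped, so triflation at the less hindered C7 oxygen should give the enol triflate with oxygen cis to C9, that is 7Z.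

Step 10
Reactants: 25 methyl hex-5-ynoate; 26 pinacolborane
Product: 27 methyl (E)-6-(4,4,5,5-tetramethyl-1,3,2-dioxaborolan-2-yl)hex-5-enoate
Conditions: HBpin, Cp2Zr(H)Cl (5 mol%), Et3N (10 mol%), neat, 60 °C
Reagents that add atoms: pinacolborane 26, CC1(C)OBOC1(C)C
Why: Zirconium-catalysed hydroboration of the terminal alkyne with pinacolborane is a syn, anti-Markovnikov addition and gives the (E)-alkenylboronate, the future C5=C6, without touching the ester.

Step 11
Reactants: 24 (Z)-[(2R)-2-(tert-butyldimethylsilyloxy)-4-chloro-2-[(Z)-oct-2-enyl]-5-oxocyclopent-3-en-1-ylidene]methyl trifluoromethanesulfonate; 27 methyl (E)-6-(4,4,5,5-tetramethyl-1,3,2-dioxaborolan-2-yl)hex-5-enoate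
Product: 28 methyl (5E,7Z)-7-[(2R)-2-(tert-butyldimethylsilyloxy)-4-chloro-2-[(Z)-oct-2-enyl]-5-oxocyclopent-3-en-1-ylidene]hept-5-enoate
Conditions: Pd(PPh3)4 (5 mol%), K3PO4, THF–H2O, rt, dark
Reagents that add atoms: methyl (E)-6-(4,4,5,5-tetramethyl-1,3,2-dioxaborolan-2-yl)hex-5-enoate 27, COC(=O)CCC/C=C/B1OC(C)(C)C(C)(C)O1
Why: Suzuki–Miyaura coupling forms C6–C7 with retention at both alkenyl carbons, so the 7Z geometry of the triflate and the 5E geometry of the boronate carry into the dienylidene; the vinylogous acyl triflate should add to Pd(0) far faster than the C10–Cl bond, and phosphate at room temperature spares the ester and the silyl ether.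

Step 12
Reactants: 28 methyl (5E,7Z)-7-[(2R)-2-(tert-butyldimethylsilyloxy)-4-chloro-2-[(Z)-oct-2-enyl]-5-oxocyclopent-3-en-1-ylidene]hept-5-enoate
Product: 29 chlorovulone III
Conditions: HF·pyridine, pyridine, THF, 0 °C → rt
Reagents that add atoms: none
Why: Fluoride cleavage of the tertiary silyl ether with buffered HF·pyridine is mildly acidic, which the base-sensitive cross-conjugated dienone, the methyl ester and the three geometry-defined alkenes should tolerate; no stereocentre is affected.

**Compound list**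

1 | (Z)-non-3-en-1-ol | CCCCC/C=C\CCO | starting material
2 | (Z)-non-3-enoic acid | CCCCC/C=C\CC(=O)O | intermediate
3 | tert-butyldimethylsilyl chloride | CC(C)(C)[Si](C)(C)Cl | starting material
4 | tert-butyldimethylsilyl (Z)-non-3-enoate | CCCCC/C=C\CC(=O)O[Si](C)(C)C(C)(C)C | intermediate
5 | dimethyltitanocene (cyclopentadienyl rings drawn σ-bound) | C[Ti](C)(C1C=CC=C1)C1C=CC=C1 | starting material
6 | titanocene methylidene (cyclopentadienyl rings drawn σ-bound) | C=[Ti](C1C=CC=C1)C1C=CC=C1 | intermediate
7 | tert-butyl{[(4Z)-deca-1,4-dien-2-yl]oxy}dimethylsilane | CCCCC/C=C\CC(=C)O[Si](C)(C)C(C)(C)C | intermediate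
8 | trichloroacetyl chloride | ClC(Cl)(Cl)C(Cl)=O | starting material
9 | dichloroketene | O=C=C(Cl)Cl | intermediate
10 | racemic 3-(tert-butyldimethylsilyloxy)-2,2-dichloro-3-[(Z)-oct-2-enyl]cyclobutan-1-one | CCCCC/C=C\CC1(O[Si](C)(C)C(C)(C)C)CC(=O)C1(Cl)Cl | intermediate
11 | 3-(tert-butyldimethylsilyloxy)-3-[(Z)-oct-2-enyl]cyclobutan-1-one (achiral) | CCCCC/C=C\CC1(O[Si](C)(C)C(C)(C)C)CC(=O)C1 | intermediate
12 | chlorotrimethylsilane | C[Si](C)(C)Cl | starting material
13 | lithium (S)-3-(tert-butyldimethylsilyloxy)-3-[(Z)-oct-2-enyl]cyclobut-1-en-1-olate | CCCCC/C=C\C[C@@]1(O[Si](C)(C)C(C)(C)C)C=C(O[Li])C1 | intermediate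
14 | (S)-3-(tert-butyldimethylsilyloxy)-3-[(Z)-oct-2-enyl]-1-(trimethylsilyloxy)cyclobut-1-ene | CCCCC/C=C\C[C@@]1(O[Si](C)(C)C(C)(C)C)C=C(O[Si](C)(C)C)C1 | intermediate
15 | chloroform | ClC(Cl)Cl | starting material
16 | dichlorocarbene | Cl[C]Cl | intermediate
17 | (3S)-3-(tert-butyldimethylsilyloxy)-5,5-dichloro-3-[(Z)-oct-2-enyl]-1-(trimethylsilyloxy)bicyclo[2.1.0]pentane (cis-fused, either face) | CCCCC/C=C\C[C@@]1(O[Si](C)(C)C(C)(C)C)C2C(Cl)(Cl)C2(O[Si](C)(C)C)C1 | intermediate
18 | (S)-4-(tert-butyldimethylsilyloxy)-2-chloro-4-[(Z)-oct-2-enyl]cyclopent-2-en-1-one | CCCCC/C=C\C[C@@]1(O[Si](C)(C)C(C)(C)C)C=C(Cl)C(=O)C1 | intermediate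
19 | 2,2,2-trifluoroethyl formate | O=COCC(F)(F)F | starting material
20 | lithium (S)-3-(tert-butyldimethylsilyloxy)-5-chloro-3-[(Z)-oct-2-enyl]cyclopenta-1,4-dien-1-olate (C8 enolate of 18) | CCCCC/C=C\C[C@@]1(O[Si](C)(C)C(C)(C)C)C=C(Cl)C(O[Li])=C1 | intermediate
21 | (4R,5Z)-4-(tert-butyldimethylsilyloxy)-2-chloro-5-(hydroxymethylidene)-4-[(Z)-oct-2-enyl]cyclopent-2-en-1-one | CCCCC/C=C\C[C@@]1(O[Si](C)(C)C(C)(C)C)C=C(Cl)C(=O)/C1=C\O | intermediate
22 | trifluoromethanesulfonic anhydride | O=S(=O)(OS(=O)(=O)C(F)(F)F)C(F)(F)F | starting material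
23 | lithium (Z)-[(2R)-2-(tert-butyldimethylsilyloxy)-4-chloro-2-[(Z)-oct-2-enyl]-5-oxocyclopent-3-en-1-ylidene]methanolate (lithium bridging the C7 and C9 oxygens) | CCCCC/C=C\C[C@@]1(O[Si](C)(C)C(C)(C)C)C=C(Cl)C(=O)/C1=C\O[Li] | intermediate
24 | (Z)-[(2R)-2-(tert-butyldimethylsilyloxy)-4-chloro-2-[(Z)-oct-2-enyl]-5-oxocyclopent-3-en-1-ylidene]methyl trifluoromethanesulfonate | CCCCC/C=C\C[C@@]1(O[Si](C)(C)C(C)(C)C)C=C(Cl)C(=O)/C1=C\OS(=O)(=O)C(F)(F)F | intermediate
25 | methyl hex-5-ynoate | COC(=O)CCCC#C | starting material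
26 | pinacolborane | CC1(C)OBOC1(C)C | starting material
27 | methyl (E)-6-(4,4,5,5-tetramethyl-1,3,2-dioxaborolan-2-yl)hex-5-enoate | COC(=O)CCC/C=C/B1OC(C)(C)C(C)(C)O1 | intermediate
28 | methyl (5E,7Z)-7-[(2R)-2-(tert-butyldimethylsilyloxy)-4-chloro-2-[(Z)-oct-2-enyl]-5-oxocyclopent-3-en-1-ylidene]hept-5-enoate | CCCCC/C=C\C[C@@]1(O[Si](C)(C)C(C)(C)C)C=C(Cl)C(=O)/C1=C\C=C\CCCC(=O)OC | intermediate
29 | chlorovulone III, methyl (5E,7Z)-7-[(2R)-4-chloro-2-hydroxy-2-[(Z)-oct-2-enyl]-5-oxocyclopent-3-en-1-ylidene]hept-5-enoate | CCCCC/C=C\C[C@@]1(O)C=C(Cl)C(=O)/C1=C\C=C\CCCC(=O)OC | target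

**Step count**

Total: 12 steps. Longest linear sequence: 11 steps (steps 1–9, 11, 12); step 10 is the side branch.

**Steps most likely to fail**

Step 6. The amide may discriminate poorly between the enantiotopic C8 and C11 methylenes, because the two ring faces (siloxy against CH2) differ only modestly and the sense of induction then depends on a weak facial bias. Loss of silanolate from the enolate, leading to a cyclobutenone, may also compete with silylation. The enantiomeric purity would be assayed on 18. Fallback, from 11 back to 18: unselective enolisation (LDA, TMSCl, THF, −78 °C) should give racemic 3-(tert-butyldimethylsilyloxy)-3-[(Z)-oct-2-enyl]-1-(trimethylsilyloxy)cyclobut-1-ene F1. Ring expansion under the conditions of step 7 should give racemic 4-(tert-butyldimethylsilyloxy)-2-chloro-4-[(Z)-oct-2-enyl]cyclopent-2-en-1-one F2. Preparative chromatography on a chiral stationary phase (cellulose tris(3,5-dimethylphenylcarbamate)) then separates 18 from (R)-4-(tert-butyldimethylsilyloxy)-2-chloro-4-[(Z)-oct-2-enyl]cyclopent-2-en-1-one F3, which is discarded.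

Step 7. Alkoxide may cleave the trimethylsilyl enol ether before the carbene is captured. It may also deprotonate the product at C8, after which silanolate is lost and the ring decomposes, and some carbene may add to C14=C15. Fallback, from 14 back to 18, with the one-carbon enlargement done without base and the chlorine introduced afterwards:
- Simmons–Smith cyclopropanation of 14 (Et2Zn, CH2I2, Et2O, 0 °C) should give (3S)-3-(tert-butyldimethylsilyloxy)-3-[(Z)-oct-2-enyl]-1-(trimethylsilyloxy)bicyclo[2.1.0]pentane F4.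
- Oxidative opening of the siloxycyclopropane with FeCl3 in DMF (Ito–Saegusa type) should give (4S)-4-(tert-butyldimethylsilyloxy)-3-chloro-4-[(Z)-oct-2-enyl]cyclopentan-1-one F5.
- Sodium acetate in methanol should eliminate HCl to give (S)-4-(tert-butyldimethylsilyloxy)-4-[(Z)-oct-2-enyl]cyclopent-2-en-1-one F6.
- Nucleophilic epoxidation (H2O2, NaOH, MeOH, 0 °C), which leaves the isolated alkene alone, should give (4S)-4-(tert-butyldimethylsilyloxy)-2,3-epoxy-4-[(Z)-oct-2-enyl]cyclopentan-1-one F7.
- Hydrogen chloride in THF at 0 °C should open the epoxide at C10 to (4S)-4-(tert-butyldimethylsilyloxy)-2-chloro-3-hydroxy-4-[(Z)-oct-2-enyl]cyclopentan-1-one F8, which dehydrates in the same flask to 18.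

Step 9. Geometric control may be lost if the lithium chelate opens, giving the 7E triflate as well. Sulfonylation may also occur at the C9 oxygen, and the vinylogous acyl triflate may hydrolyse before coupling. Fallback, from 18 back to 28, by the classical aldol–dehydration way to alkylidenecyclopentenones, which replaces steps 8, 9 and 11:
- Methyl (E)-7-oxohept-5-enoate F9 is made by Wittig reaction of methyl 5-oxopentanoate with (triphenylphosphoranylidene)acetaldehyde.
- The lithium dienolate 20 (LDA, THF, −78 °C) is added to F9 and should give methyl (5E)-7-[(2S)-2-(tert-butyldimethylsilyloxy)-4-chloro-2-[(Z)-oct-2-enyl]-5-oxocyclopent-3-en-1-yl]-7-hydroxyhept-5-enoate F10.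
- MsCl and Et3N in CH2Cl2 should convert F10 into methyl (5E)-7-[(2S)-2-(tert-butyldimethylsilyloxy)-4-chloro-2-[(Z)-oct-2-enyl]-5-oxocyclopent-3-en-1-yl]-7-(methylsulfonyloxy)hept-5-enoate F11, which eliminates under the same conditions.
- The elimination should give 28 together with its 7E isomer, methyl (5E,7E)-7-[(2R)-2-(tert-butyldimethylsilyloxy)-4-chloro-2-[(Z)-oct-2-enyl]-5-oxocyclopent-3-en-1-ylidene]hept-5-enoate F12. The two are separated by chromatography, and F12 is re-equilibrated by irradiation and recycled.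

**Further compounds**

F1 | step 6 | racemic 3-(tert-butyldimethylsilyloxy)-3-[(Z)-oct-2-enyl]-1-(trimethylsilyloxy)cyclobut-1-ene | CCCCC/C=C\CC1(O[Si](C)(C)C(C)(C)C)C=C(O[Si](C)(C)C)C1
F2 | step 6 | racemic 4-(tert-butyldimethylsilyloxy)-2-chloro-4-[(Z)-oct-2-enyl]cyclopent-2-en-1-one | CCCCC/C=C\CC1(O[Si](C)(C)C(C)(C)C)C=C(Cl)C(=O)C1
F3 | step 6 | (R)-4-(tert-butyldimethylsilyloxy)-2-chloro-4-[(Z)-oct-2-enyl]cyclopent-2-en-1-one | CCCCC/C=C\C[C@]1(O[Si](C)(C)C(C)(C)C)C=C(Cl)C(=O)C1
F4 | step 7 | (3S)-3-(tert-butyldimethylsilyloxy)-3-[(Z)-oct-2-enyl]-1-(trimethylsilyloxy)bicyclo[2.1.0]pentane (cis-fused, either face) | CCCCC/C=C\C[C@@]1(O[Si](C)(C)C(C)(C)C)C2CC2(O[Si](C)(C)C)C1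
F5 | step 7 | (4S)-4-(tert-butyldimethylsilyloxy)-3-chloro-4-[(Z)-oct-2-enyl]cyclopentan-1-one (C3 epimers) | CCCCC/C=C\C[C@@]1(O[Si](C)(C)C(C)(C)C)C(Cl)CC(=O)C1
F6 | step 7 | (S)-4-(tert-butyldimethylsilyloxy)-4-[(Z)-oct-2-enyl]cyclopent-2-en-1-one | CCCCC/C=C\C[C@@]1(O[Si](C)(C)C(C)(C)C)C=CC(=O)C1
F7 | step 7 | (4S)-4-(tert-butyldimethylsilyloxy)-2,3-epoxy-4-[(Z)-oct-2-enyl]cyclopentan-1-one (epoxide face not assigned) | CCCCC/C=C\C[C@@]1(O[Si](C)(C)C(C)(C)C)C2OC2C(=O)C1
F8 | step 7 | (4S)-4-(tert-butyldimethylsilyloxy)-2-chloro-3-hydroxy-4-[(Z)-oct-2-enyl]cyclopentan-1-one (C2 and C3 not assigned) | CCCCC/C=C\C[C@@]1(O[Si](C)(C)C(C)(C)C)C(O)C(Cl)C(=O)C1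
F9 | step 9 | methyl (E)-7-oxohept-5-enoate | COC(=O)CCC/C=C/C=O
F10 | step 9 | methyl (5E)-7-[(2S)-2-(tert-butyldimethylsilyloxy)-4-chloro-2-[(Z)-oct-2-enyl]-5-oxocyclopent-3-en-1-yl]-7-hydroxyhept-5-enoate (C7 and C8 epimers) | CCCCC/C=C\C[C@@]1(O[Si](C)(C)C(C)(C)C)C=C(Cl)C(=O)C1C(O)/C=C/CCCC(=O)OC
F11 | step 9 | methyl (5E)-7-[(2S)-2-(tert-butyldimethylsilyloxy)-4-chloro-2-[(Z)-oct-2-enyl]-5-oxocyclopent-3-en-1-yl]-7-(methylsulfonyloxy)hept-5-enoate (C7 and C8 epimers) | CCCCC/C=C\C[C@@]1(O[Si](C)(C)C(C)(C)C)C=C(Cl)C(=O)C1C(OS(C)(=O)=O)/C=C/CCCC(=O)OC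
F12 | step 9 | methyl (5E,7E)-7-[(2R)-2-(tert-butyldimethylsilyloxy)-4-chloro-2-[(Z)-oct-2-enyl]-5-oxocyclopent-3-en-1-ylidene]hept-5-enoate | CCCCC/C=C\C[C@@]1(O[Si](C)(C)C(C)(C)C)C=C(Cl)C(=O)/C1=C/C=C/CCCC(=O)OC
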